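Ring B of the target carries the C7 tertiary carbinol 1,4 across from C4a, so the C7 oxygen is read as the ring oxygen of a furan. The route rests on disconnecting C7–C8 and C4a–C8a: an intramolecular Diels–Alder reaction of a 2-methyl-3-silyloxyfuran, tethered through C4–C3–O2–C1 to an (E)-alkenylboronate (an E-enol equivalent), then strain-releasing opening of the 7-oxanorbornene bridge. One operation closes pyran ring A and carbocycle B, sets C7, C8 and C8a as a group, and unveils the C4a=C5–C6=O enone. Its precursor is a monocyclic 3(2H)-furanone with one sacrificial stereocentre (C3, from glycidol) that is erased when C3=C4 is introduced.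

Key step: step 8

Remark: locants C1–C8a and O2 are those of the isochromenone core of the target and denote the same atoms throughout. The lactate-derived centre (future C7) is flattened in step 8, so its configuration in 7–13 is immaterial.

Step 1
Reactants: 1 (S)-glycidol
Product: 2 (R)-2-{[(4-methoxybenzyl)oxy]methyl}oxirane
Conditions: NaH, PMBCl, TBAI (cat.), DMF, 0 °C to rt
Reagents that add atoms: 4-methoxybenzyl chloride, COc1ccc(CCl)cc1
Why: Williamson ether synthesis on the primary alkoxide leaves the oxirane stereocentre untouched (a Payne shift of glycidol is degenerate), and only the CIP descriptor changes from S to R.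

Step 2
Reactants: 2 (R)-2-{[(4-methoxybenzyl)oxy]methyl}oxirane; 3 lithium acetylide–ethylenediamine complex
Product: 4 (R)-1-[(4-methoxybenzyl)oxy]pent-4-yn-2-ol
Conditions: DMSO, rt
Reagents that add atoms: none
Why: SN2 opening of a terminal epoxide by an acetylide occurs at the unsubstituted carbon, so the carbinol centre (future C3, R) is carried over unchanged.

Step 3
Reactants: 4 (R)-1-[(4-methoxybenzyl)oxy]pent-4-yn-2-ol; 5 allyl bromide
Product: 6 (R)-1-({[2-(allyloxy)pent-4-yn-1-yl]oxy}methyl)-4-methoxybenzene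
Conditions: NaH, TBAI (cat.), THF/DMF, 0 °C to rt
Reagents that add atoms: none
Why: Williamson ether synthesis installs O2–C1–C8a=C8, since NaH deprotonates only the alcohol and a benzyl-type neighbouring ether cannot migrate.

Step 4
Reactants: 7 ethyl (S)-lactate; 8 N,O-dimethylhydroxylamine hydrochloride
Product: 9 (S)-2-hydroxy-N-methoxy-N-methylpropanamide
Conditions: i-PrMgCl (3 equiv), THF, −20 to 0 °C
Reagents that add atoms: none
Why: Aminolysis of the ester by the magnesium amide gives the Weinreb amide directly, the hydroxyl being masked in situ as its magnesium alkoxide.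

Step 5
Reactants: 6 (R)-1-({[2-(allyloxy)pent-4-yn-1-yl]oxy}methyl)-4-methoxybenzene; 9 (S)-2-hydroxy-N-methoxy-N-methylpropanamide
Product: 10 (2S,7R)-7-(allyloxy)-2-hydroxy-8-[(4-methoxybenzyl)oxy]oct-4-yn-3-one
Conditions: 6, n-BuLi, THF, −78 °C; then 9 (pre-treated with i-PrMgCl, 1 equiv), −78 to 0 °C
Reagents that add atoms: none
Why: Weinreb ketone synthesis, in which the lithium acetylide adds once to the chelated amide and the ynone is released only on work-up.

Step 6
Reactants: 10 (2S,7R)-7-(allyloxy)-2-hydroxy-8-[(4-methoxybenzyl)oxy]oct-4-yn-3-one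
Product: 11 (2S)-5-{(2R)-2-(allyloxy)-3-[(4-methoxybenzyl)oxy]propyl}-2-methylfuran-3(2H)-one
Conditions: (Ph3P)AuCl/AgOTf (5 mol %), PhMe, rt
Reagents that add atoms: none
Why: Gold(I)-catalysed 5-endo-dig cycloisomerisation of an α'-hydroxy ynone gives the 3(2H)-furanone under neutral conditions, which avoids base-induced loss of the β-alkoxy group at C3.

Step 7
Reactants: 11 (2S)-5-{(2R)-2-(allyloxy)-3-[(4-methoxybenzyl)oxy]propyl}-2-methylfuran-3(2H)-one; 12 vinylboronic acid pinacol ester
Product: 13 (2S)-5-{(2R)-3-[(4-methoxybenzyl)oxy]-2-{[(E)-3-(pinacolboryl)allyl]oxy}propyl}-2-methylfuran-3(2H)-one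
Conditions: Hoveyda–Grubbs II (5 mol %), 1,4-benzoquinone (10 mol %), CH2Cl2, 40 °C
Reagents that add atoms: none
Why: Olefin cross metathesis of a terminal allyl ether with vinyl-Bpin is E-selective, and the trisubstituted, electron-poor furanone alkene does not take part.

Step 8
Reactants: 13 (2S)-5-{(2R)-3-[(4-methoxybenzyl)oxy]-2-{[(E)-3-(pinacolboryl)allyl]oxy}propyl}-2-methylfuran-3(2H)-one
Product: 16 (3R,7R,8S,8aS)-3-{[(4-methoxybenzyl)oxy]methyl}-7-methyl-8-(pinacolboryl)-7-(triethylsilyloxy)-1,3,4,7,8,8a-hexahydro-6H-isochromen-6-one, via silyloxyfuran 14 (not isolated), via oxa-bridged cycloadduct 15 (not isolated)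
Conditions: TESOTf (1.1 equiv), Et3N (2 equiv), PhMe, 0 °C to rt; then diluted to 5 mM, BHT (cat.), degassed, 140 °C, sealed tube
Reagents that add atoms: triethylsilyl trifluoromethanesulfonate, CC[Si](CC)(CC)OS(=O)(=O)C(F)(F)F
Why: Soft enolisation at C7–H aromatises furanone 13 to the electron-rich 3-silyloxyfuran 14, whose termini C7 and C4a add suprafacially to the tethered (E)-alkenylboronate (normal electron demand, LUMO lowered by the vacant boron p orbital) to give 7-oxanorbornene 15, after which the C6 silyl enol ether expels the strained, tertiary and allylic C4a–O bond and the silyl group passes from O6 to the adjacent C7 alkoxide, so that a reversible furan cycloaddition is drained irreversibly into enone 16. The closest known reaction types are the intramolecular Diels–Alder reaction of donor-substituted furans (which accept weakly activated alkenes because the adduct ring-opens), Diels–Alder reactions of alkenylboronates as enol equivalents, and the silyl triflate/amine-induced β-elimination of 7-oxanorbornan-2-ones. Carbocycle B is the six-membered cycloaddition ring itself (bonds C7–C8 and C4a–C8a), and pyran ring A is the tether ring of a type 1 intramolecular cycloaddition, closed by the C4a–C8a bond through a chair-like C4–C3–O2–C1 tether that can span bridgehead C4a and C8a only in the exo orientation, syn to the oxygen bridge. C7 is fixed by the bridge oxygen that becomes its OH, C8a by the exo tether (C1 cis to the C7 oxygen), C8 by the E geometry (boron endo, trans to C1 and to the C7 oxygen), and the absolute sense by C3, whose CH2OPMB group takes the equatorial site of the chair tether because the axial site is 1,3-diaxial to the bridge oxygen. The step needs facial selectivity (secured by C3, with the minor diastereomer removable at 16), regiochemistry (imposed by the tether) and cleavage of C4a–O rather than C7–O (secured by the vinylogous push of the enol ether, against which the C8–B bond of a pinacol boronate is only a weak β-donor).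

Step 9
Reactants: 16 (3R,7R,8S,8aS)-3-{[(4-methoxybenzyl)oxy]methyl}-7-methyl-8-(pinacolboryl)-7-(triethylsilyloxy)-1,3,4,7,8,8a-hexahydro-6H-isochromen-6-one
Product: 18 (3R,7R,8S,8aS)-7,8-dihydroxy-3-{[(4-methoxybenzyl)oxy]methyl}-7-methyl-1,3,4,7,8,8a-hexahydro-6H-isochromen-6-one, via hydroxy silyl ether 17 (not isolated)
Conditions: NaBO3·4H2O, THF/H2O, rt; then 1 M HCl, rt
Reagents that add atoms: sodium perborate, [Na+].[O-]OB=O
Why: Boronate oxidation proceeds by 1,2-migration of C8 from boron to oxygen with retention, which gives the C8 alcohol trans to the C7 oxygen, and dilute acid then hydrolyses the tertiary TES ether without touching the PMB ether.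

Step 10
Reactants: 19 2,4-dihydroxy-6-methylbenzaldehyde
Product: 20 2,4-bis(methoxymethoxy)-6-methylbenzaldehyde
Conditions: NaH, MOMCl, DMF, 0 °C to rt
Reagents that add atoms: chloromethyl methyl ether, COCCl
Why: O-alkylation of both phenoxides gives the bis-MOM ether, the strong base overcoming the hydrogen bond of the ortho phenol.

Step 11
Reactants: 20 2,4-bis(methoxymethoxy)-6-methylbenzaldehyde
Product: 21 2,4-bis(methoxymethoxy)-6-methylbenzoic acid
Conditions: NaClO2, NaH2PO4, 2-methyl-2-butene, t-BuOH/H2O, rt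
Reagents that add atoms: sodium chlorite, [Na+].[O-]Cl=O
Why: Pinnick oxidation converts the hindered aldehyde into the acid at buffered pH, and the alkene scavenger protects the electron-rich ring from hypochlorous acid.

Step 12
Reactants: 18 (3R,7R,8S,8aS)-7,8-dihydroxy-3-{[(4-methoxybenzyl)oxy]methyl}-7-methyl-1,3,4,7,8,8a-hexahydro-6H-isochromen-6-one; 21 2,4-bis(methoxymethoxy)-6-methylbenzoic acid
Product: 22 (3R,7R,8S,8aS)-7-hydroxy-3-{[(4-methoxybenzyl)oxy]methyl}-7-methyl-6-oxo-1,3,4,7,8,8a-hexahydro-6H-isochromen-8-yl 2,4-bis(methoxymethoxy)-6-methylbenzoate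
Conditions: EDC·HCl, DMAP, CH2Cl2, rt
Reagents that add atoms: none
Why: Steglich esterification acylates the equatorial secondary C8–OH in preference to the tertiary C7–OH without breaking any bond at a stereocentre, and C7 has no α-hydrogen through which the new β-acyloxy ketone could eliminate.

Step 13
Reactants: 22 (3R,7R,8S,8aS)-7-hydroxy-3-{[(4-methoxybenzyl)oxy]methyl}-7-methyl-6-oxo-1,3,4,7,8,8a-hexahydro-6H-isochromen-8-yl 2,4-bis(methoxymethoxy)-6-methylbenzoate
Product: 23 (3R,7R,8S,8aS)-7-hydroxy-3-(hydroxymethyl)-7-methyl-6-oxo-1,3,4,7,8,8a-hexahydro-6H-isochromen-8-yl 2,4-bis(methoxymethoxy)-6-methylbenzoate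
Conditions: DDQ, CH2Cl2/pH 7 buffer, 0 °C
Reagents that add atoms: none
Why: Oxidative PMB cleavage by DDQ is neutral and orthogonal to the MOM ethers, the ester and the enone.

Step 14
Reactants: 23 (3R,7R,8S,8aS)-7-hydroxy-3-(hydroxymethyl)-7-methyl-6-oxo-1,3,4,7,8,8a-hexahydro-6H-isochromen-8-yl 2,4-bis(methoxymethoxy)-6-methylbenzoate
Product: 25 (7R,8S,8aS)-3-formyl-7-hydroxy-7-methyl-6-oxo-1,7,8,8a-tetrahydro-6H-isochromen-8-yl 2,4-bis(methoxymethoxy)-6-methylbenzoate, via aldehyde 24 (not isolated)
Conditions: IBX (4 equiv), DMSO, rt to 65 °C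
Reagents that add atoms: none
Why: IBX oxidises the primary alcohol to α-alkoxy aldehyde 24 and then dehydrogenates it (IBX dehydrogenation of carbonyl compounds): the aldehyde enolises at C3, and the iodine(V) enol adduct loses an allylic C4–H to give the conjugated C3=C4–C4a=C5 dienol ether, which erases the sacrificial C3 centre and leaves C7, C8 and C8a untouched.

Step 15
Reactants: 25 (7R,8S,8aS)-3-formyl-7-hydroxy-7-methyl-6-oxo-1,7,8,8a-tetrahydro-6H-isochromen-8-yl 2,4-bis(methoxymethoxy)-6-methylbenzoate; 26 tert-butyl (triphenylphosphoranylidene)acetate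
Product: 27 (7R,8S,8aS)-3-[(E)-3-tert-butoxy-3-oxoprop-1-enyl]-7-hydroxy-7-methyl-6-oxo-1,7,8,8a-tetrahydro-6H-isochromen-8-yl 2,4-bis(methoxymethoxy)-6-methylbenzoate
Conditions: CH2Cl2, rt
Reagents that add atoms: none
Why: The Wittig reaction of a stabilised ylide with the aldehyde is E-selective, and the ylide is too weak a base to deprotonate C8a–H.

Step 16
Reactants: 27 (7R,8S,8aS)-3-[(E)-3-tert-butoxy-3-oxoprop-1-enyl]-7-hydroxy-7-methyl-6-oxo-1,7,8,8a-tetrahydro-6H-isochromen-8-yl 2,4-bis(methoxymethoxy)-6-methylbenzoate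
Product: 28 target
Conditions: TFA/CH2Cl2 (1:4), 0 °C to rt; aqueous work-up
Reagents that add atoms: none
Why: Acidolysis removes the tert-butyl ester and both aryl MOM ethers together, while the push–pull dienol ether, the α-ketol (whose cation is destabilised by the ketone) and the base-sensitive C8 ester tolerate acid.

Compound list
1 | (S)-glycidol | OC[C@H]1CO1 | starting material
2 | (R)-2-{[(4-methoxybenzyl)oxy]methyl}oxirane | COc1ccc(COC[C@H]2CO2)cc1 | intermediate
3 | lithium acetylide–ethylenediamine complex | [Li+].[C-]#C.NCCN | starting material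
4 | (R)-1-[(4-methoxybenzyl)oxy]pent-4-yn-2-ol | C#CC[C@@H](O)COCc1ccc(OC)cc1 | intermediate
5 | allyl bromide | C=CCBr | starting material
6 | (R)-1-({[2-(allyloxy)pent-4-yn-1-yl]oxy}methyl)-4-methoxybenzene | C#CC[C@@H](OCC=C)COCc1ccc(OC)cc1 | intermediate
7 | ethyl (S)-lactate | CCOC(=O)[C@H](C)O | starting material
8 | N,O-dimethylhydroxylamine hydrochloride | CNOC.Cl | starting material
9 | (S)-2-hydroxy-N-methoxy-N-methylpropanamide | C[C@H](O)C(=O)N(C)OC | intermediate
10 | (2S,7R)-7-(allyloxy)-2-hydroxy-8-[(4-methoxybenzyl)oxy]oct-4-yn-3-one | C[C@H](O)C(=O)C#CC[C@@H](OCC=C)COCc1ccc(OC)cc1 | intermediate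
11 | (2S)-5-{(2R)-2-(allyloxy)-3-[(4-methoxybenzyl)oxy]propyl}-2-methylfuran-3(2H)-one | C[C@@H]1OC(C[C@@H](OCC=C)COCc2ccc(OC)cc2)=CC1=O | intermediate
12 | vinylboronic acid pinacol ester | C=CB1OC(C)(C)C(C)(C)O1 | starting material
13 | (2S)-5-{(2R)-3-[(4-methoxybenzyl)oxy]-2-{[(E)-3-(pinacolboryl)allyl]oxy}propyl}-2-methylfuran-3(2H)-one | C[C@@H]1OC(C[C@@H](OC/C=C/B2OC(C)(C)C(C)(C)O2)COCc3ccc(OC)cc3)=CC1=O | intermediate
14 | 2-methyl-3-(triethylsilyloxy)furan carrying the (R)-configured side chain of 13 at C5 | Cc1oc(C[C@@H](OC/C=C/B2OC(C)(C)C(C)(C)O2)COCc3ccc(OC)cc3)cc1O[Si](CC)(CC)CC | intermediate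
15 | (3R,4aS,7R,8S,8aR)-4a,7-epoxy-bridged cycloadduct (C1 exo, Bpin endo, CH2OPMB equatorial, C5=C6 silyl enol ether) | C[C@]12O[C@@]3(C=C1O[Si](CC)(CC)CC)C[C@H](COCc4ccc(OC)cc4)OC[C@H]3[C@@H]2B5OC(C)(C)C(C)(C)O5 | intermediate
16 | (3R,7R,8S,8aS)-3-{[(4-methoxybenzyl)oxy]methyl}-7-methyl-8-(pinacolboryl)-7-(triethylsilyloxy)-1,3,4,7,8,8a-hexahydro-6H-isochromen-6-one | C[C@]1(O[Si](CC)(CC)CC)C(=O)C=C2C[C@H](COCc3ccc(OC)cc3)OC[C@H]2[C@@H]1B4OC(C)(C)C(C)(C)O4 | intermediate
17 | (3R,7R,8S,8aS)-8-hydroxy-3-{[(4-methoxybenzyl)oxy]methyl}-7-methyl-7-(triethylsilyloxy)-1,3,4,7,8,8a-hexahydro-6H-isochromen-6-one | C[C@]1(O[Si](CC)(CC)CC)C(=O)C=C2C[C@H](COCc3ccc(OC)cc3)OC[C@H]2[C@@H]1O | intermediate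
18 | (3R,7R,8S,8aS)-7,8-dihydroxy-3-{[(4-methoxybenzyl)oxy]methyl}-7-methyl-1,3,4,7,8,8a-hexahydro-6H-isochromen-6-one | C[C@]1(O)C(=O)C=C2C[C@H](COCc3ccc(OC)cc3)OC[C@H]2[C@@H]1O | intermediate
19 | 2,4-dihydroxy-6-methylbenzaldehyde | Cc1cc(O)cc(O)c1C=O | starting material
20 | 2,4-bis(methoxymethoxy)-6-methylbenzaldehyde | Cc1cc(OCOC)cc(OCOC)c1C=O | intermediate
21 | 2,4-bis(methoxymethoxy)-6-methylbenzoic acid | Cc1cc(OCOC)cc(OCOC)c1C(=O)O | intermediate
22 | C8 bis-MOM orsellinate of 18 | C[C@]1(O)C(=O)C=C2C[C@H](COCc3ccc(OC)cc3)OC[C@H]2[C@@H]1OC(=O)c4c(C)cc(OCOC)cc4OCOC | intermediate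
23 | (3R,7R,8S,8aS)-3-hydroxymethyl compound (22 without PMB) | C[C@]1(O)C(=O)C=C2C[C@H](CO)OC[C@H]2[C@@H]1OC(=O)c3c(C)cc(OCOC)cc3OCOC | intermediate
24 | (3R,7R,8S,8aS)-3-formyl hexahydroisochromenone ester | C[C@]1(O)C(=O)C=C2C[C@H](C=O)OC[C@H]2[C@@H]1OC(=O)c3c(C)cc(OCOC)cc3OCOC | intermediate
25 | (7R,8S,8aS)-3-formyl-1,7,8,8a-tetrahydro-6H-isochromen-6-one ester | C[C@]1(O)C(=O)C=C2C=C(C=O)OC[C@H]2[C@@H]1OC(=O)c3c(C)cc(OCOC)cc3OCOC | intermediate
26 | tert-butyl (triphenylphosphoranylidene)acetate | CC(C)(C)OC(=O)C=P(c1ccccc1)(c1ccccc1)c1ccccc1 | starting material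
27 | tert-butyl ester bis-MOM ether of the target | C[C@]1(O)C(=O)C=C2C=C(/C=C/C(=O)OC(C)(C)C)OC[C@H]2[C@@H]1OC(=O)c3c(C)cc(OCOC)cc3OCOC | intermediate
28 | target, (7R,8S,8aS) | Cc1cc(O)cc(O)c1C(=O)O[C@H]1[C@@H]2COC(/C=C/C(=O)O)=CC2=CC(=O)[C@]1(C)O | target

Total step count: 16. Longest linear sequence: 13 (steps 1–3, 5–9 and 12–16).

Steps most likely to fail

First, step 8. The alkenylboronate may be too weak a dienophile. The cycloaddition could then stall or revert before the bridge opens, while the silyloxyfuran is lost to protodesilylation or oxidation. Facial control by C3 may also be incomplete, and an unremoved minor diastereomer would later erode the enantiomeric purity. The fallback sets out from 11 and comes back at 17.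
- Cross metathesis of 11 with methyl vinyl ketone gives the (E)-enone F1, a strongly activated dienophile.
- TESOTf/Et3N converts it into the silyloxyfuran F2. This should cyclise near room temperature to the oxa-bridged adduct F3 and open to the 8-acetyl enone F4.
- A Baeyer–Villiger oxidation (m-CPBA, NaHCO3) inserts oxygen into the C8–acyl bond with retention, giving the 8-acetate F5.
- K2CO3/MeOH releases 17, which the acid stage of step 9 takes on to 18.

Second, step 14. Enolisation may run towards C8a instead of C3/C4, which leads to dehydrogenation at C1–C8a or loss of the C8 ester. Hot IBX may also attack the benzylic methyl group. The fallback sets out from 23 and comes back at 25.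
- Dess–Martin oxidation at rt gives 24, which is now isolated.
- Amine-catalysed α-selenenylation with N-(phenylselanyl)phthalimide gives the α-selanyl aldehyde F6.
- H2O2 at 0 °C forms the selenoxide F7, whose syn elimination towards C4–H delivers 25 without heat or base.

Third, step 12. Acyl transfer from a 2,6-disubstituted benzoic acid to an alcohol flanked by C7 and C8a may be too slow, so that N-acylurea formation or base-induced retro-aldol cleavage of the diol takes over. The fallback sets out from 18 and comes back at 22, and it reverses the roles of the partners.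
- Selective mesylation of the secondary alcohol gives the 8-mesylate F8.
- DBU closes the 7,8-epoxy ketone F9 by displacement from the C7 oxygen (first inversion at C8).
- The caesium salt of 21 (DMF, 50 °C) opens the epoxide at the secondary, carbonyl-remote C8 (second inversion). The hindered carboxylate thus acts as nucleophile, and the configuration at C8 is retained overall.

Further compounds
F1 | step 8 | (2S)-5-{(2R)-3-[(4-methoxybenzyl)oxy]-2-{[(E)-4-oxopent-2-enyl]oxy}propyl}-2-methylfuran-3(2H)-one | C[C@@H]1OC(C[C@@H](OC/C=C/C(C)=O)COCc2ccc(OC)cc2)=CC1=O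
F2 | step 8 | 3-(triethylsilyloxy)furan derived from F1 | Cc1oc(C[C@@H](OC/C=C/C(C)=O)COCc2ccc(OC)cc2)cc1O[Si](CC)(CC)CC
F3 | step 8 | 4a,7-epoxy-bridged cycloadduct with endo acetyl group at C8 | C[C@]12O[C@@]3(C=C1O[Si](CC)(CC)CC)C[C@H](COCc4ccc(OC)cc4)OC[C@H]3[C@@H]2C(C)=O
F4 | step 8 | (3R,7R,8S,8aS)-8-acetyl-3-{[(4-methoxybenzyl)oxy]methyl}-7-methyl-7-(triethylsilyloxy)-1,3,4,7,8,8a-hexahydro-6H-isochromen-6-one | C[C@]1(O[Si](CC)(CC)CC)C(=O)C=C2C[C@H](COCc3ccc(OC)cc3)OC[C@H]2[C@@H]1C(C)=O
F5 | step 8 | 8-acetate of 17 | C[C@]1(O[Si](CC)(CC)CC)C(=O)C=C2C[C@H](COCc3ccc(OC)cc3)OC[C@H]2[C@@H]1OC(C)=O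
F6 | step 14 | 3-(phenylselanyl) derivative of 24 (either C3 epimer serves) | C[C@]1(O)C(=O)C=C2CC(C=O)([Se]c3ccccc3)OC[C@H]2[C@@H]1OC(=O)c4c(C)cc(OCOC)cc4OCOC
F7 | step 14 | selenoxide of F6 | C[C@]1(O)C(=O)C=C2CC(C=O)([Se](=O)c3ccccc3)OC[C@H]2[C@@H]1OC(=O)c4c(C)cc(OCOC)cc4OCOC
F8 | step 12 | 8-methanesulfonate of 18 | C[C@]1(O)C(=O)C=C2C[C@H](COCc3ccc(OC)cc3)OC[C@H]2[C@@H]1OS(C)(=O)=O
F9 | step 12 | 7,8-epoxy ketone with the oxirane on the face of the former C7–OH | C[C@@]12O[C@@H]1[C@@H]3CO[C@@H](COCc4ccc(OC)cc4)CC3=CC2=O
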